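Ring A is a phloroglucinol whose C2, flanked by the C1 and C3 hydroxyls, carries the ether oxygen to ring B: the oxygenation pattern of a triketide chain oxygenated at its terminal carbon. Everything rests on cutting the C1–C2 bond of ring A, which leads back to 4-methoxy-2-pyrone 11 carrying the permethylated BCD trimer as an aryloxymethyl group at C6, so the most congested diaryl ether begins as an SN2-made alkyl aryl ether. In one operation methoxide opens the lactone and the ArOCH2 ketone enolate closes onto the freed ester, giving aromatic ring A with the A–O–B ether in place. Iterative copper coupling and Baeyer–Villiger oxidation build rings B–D; BBr3 unmasks the target.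

Key step: step 7

Remark: rings are lettered A to D from the free phloroglucinol end (A) to the pyrogallol-type end (D); the target is achiral, so no stereocentre has to be set, and "BCD-aryl" below stands for the 4-[3,5-dimethoxy-4-(3,4,5-trimethoxyphenoxy)phenoxy]-3,5-dimethoxyphenyl group.

Step 1
Reactants: 1 3,4,5-trimethoxyphenol; 2 4-bromo-3,5-dimethoxybenzaldehyde
Product: 3 3,5-dimethoxy-4-(3,4,5-trimethoxyphenoxy)benzaldehyde (CD aldehyde)
Conditions: CuI (10 mol%), picolinic acid (20 mol%), K3PO4 (2 equiv), DMSO, 100 °C, argon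
Reagents that add atoms: none
Why: Ullmann-type copper-catalysed diaryl ether synthesis, in which the unhindered phenoxide of 1 should displace bromide from 2, whose C–Br bond is activated by the para formyl group, under a picolinic acid ligand system chosen for its tolerance of ortho,ortho'-disubstituted aryl halides.

Step 2
Reactants: 3 CD aldehyde
Product: 5 3,5-dimethoxy-4-(3,4,5-trimethoxyphenoxy)phenol (CD phenol), via CD aryl formate 4 (not isolated)
Conditions: mCPBA, NaHCO3, CH2Cl2, 0 °C to rt; aq. Na2S2O3 wash; then K2CO3 (cat.), MeOH, rt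
Reagents that add atoms: mCPBA (3-chloroperoxybenzoic acid), O=C(OO)c1cccc(Cl)c1
Why: Baeyer–Villiger (Dakin-type) oxidation, in which the electron-rich aryl group with a para oxygen donor should migrate in preference to hydride, as it does for 3,4,5-trimethoxybenzaldehyde, and the labile aryl formate is then cleaved by base-catalysed methanolysis without touching the ethers.

Step 3
Reactants: 5 CD phenol; 2 4-bromo-3,5-dimethoxybenzaldehyde
Product: 6 4-[3,5-dimethoxy-4-(3,4,5-trimethoxyphenoxy)phenoxy]-3,5-dimethoxybenzaldehyde (BCD aldehyde)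
Conditions: CuI (10 mol%), picolinic acid (20 mol%), K3PO4 (2 equiv), DMSO, 100 °C, argon
Reagents that add atoms: none
Why: The same Ullmann-type coupling as in step 1; the phenol oxygen of 5 is flanked only by hydrogens, so the steric demand again lies solely in the bromide.

Step 4
Reactants: 6 BCD aldehyde
Product: 8 4-[3,5-dimethoxy-4-(3,4,5-trimethoxyphenoxy)phenoxy]-3,5-dimethoxyphenol (BCD phenol), via BCD aryl formate 7 (not isolated)
Conditions: mCPBA, NaHCO3, CH2Cl2, 0 °C to rt; aq. Na2S2O3 wash; then K2CO3 (cat.), MeOH, rt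
Reagents that add atoms: mCPBA (3-chloroperoxybenzoic acid), O=C(OO)c1cccc(Cl)c1
Why: A second Baeyer–Villiger oxidation on the same 4-aryloxy-3,5-dimethoxybenzaldehyde motif as in step 2, followed by methanolysis of the formate.

Step 5
Reactants: 9 4-methoxy-6-methyl-2H-pyran-2-one
Product: 10 6-(bromomethyl)-4-methoxy-2H-pyran-2-one
Conditions: NBS (1.05 equiv), AIBN (cat.), PhCF3 (or CCl4), reflux
Reagents that add atoms: NBS (N-bromosuccinimide), O=C1CCC(=O)N1Br
Why: Wohl–Ziegler radical bromination of the C6 methyl group, which is allylic to the ring enol-ether double bond; radical-chain conditions in a non-polar solvent suppress ionic bromination at C3.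

Step 6
Reactants: 8 BCD phenol; 10 6-(bromomethyl)-4-methoxy-2H-pyran-2-one
Product: 11 6-[(BCD-aryloxy)methyl]-4-methoxy-2H-pyran-2-one
Conditions: K2CO3 (1.5 equiv), acetone, 50 °C
Reagents that add atoms: none
Why: Williamson ether synthesis, an SN2 displacement of a primary allylic-type bromide by an unhindered phenoxide under carbonate conditions that leave the pyrone ring closed, so the future A–O–B link is made without any aryl coupling.

Step 7
Reactants: 11 6-[(BCD-aryloxy)methyl]-4-methoxy-2H-pyran-2-one
Product: 14 2-(BCD-aryloxy)-5-methoxybenzene-1,3-diol (ring A closed), via ring-opened keto ester 12 (not isolated), via cyclohexenedione keto tautomer 13 (not isolated)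
Conditions: NaOMe (5 equiv), dry MeOH, sealed tube, 120–160 °C, argon; then 1 M HCl, 0 °C
Reagents that add atoms: none
Why: Methoxide adds to the lactone carbonyl (pyrone C2) and expels the C6 enol oxygen, unmasking keto ester 12 as its sodium enolate with the ester and the ketone-bearing chain still cis across the enol-ether double bond, as the ring held them. Fast proton exchange in methanol makes the ArOCH2 enolate (acidified by the aryloxy oxygen) available, and its carbon attacks the ester carbonyl in a Claisen (Dieckmann-type) condensation that forms C1–C2 of ring A by a 6-exo-trig (enolexo) closure; loss of methoxide gives 13, which enolises to the resorcinolate of 14. The closest known reaction is the methoxide-promoted isomerisation of 4-methoxy-6-methyl-2-pyrone 9 to 5-methoxyresorcinol, here run on a homologue whose nucleophilic carbon carries an aryloxy group. No stereocentre survives, since the one sp3 CH(OAr) carbon of 13 becomes aromatic C2. The selectivity needed is C-acylation through the ArOCH2 enolate: the more stable C4 enolate could only close a four-membered ring and O-acylation merely returns 11, so both are unproductive and reversible, whereas aromatisation and deprotonation of 14 by the excess base make the desired closure irreversible. The BCD methyl and diaryl ethers are inert to methoxide, and exchange at the pyrone 4-OMe or at the ester is degenerate because base and solvent match the methyl groups.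

Step 8
Reactants: 14 2-(BCD-aryloxy)-5-methoxybenzene-1,3-diol
Product: 15 2-{4-[4-(3,4,5-trihydroxyphenoxy)-3,5-dihydroxyphenoxy]-3,5-dihydroxyphenoxy}benzene-1,3,5-triol (target)
Conditions: BBr3 (16 equiv), CH2Cl2, −78 °C to rt, argon; then degassed H2O, 0 °C; Sephadex LH-20 or reversed-phase chromatography under argon
Reagents that add atoms: none
Why: Lewis-acid cleavage of aryl methyl ethers with BBr3 (bromide attacks the methyl group of the boron–ether complex), to which diaryl ether links are inert; the excess covers the two free hydroxyls and all eight methoxy groups, and the aryl borates are hydrolysed on quench.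

Compound list
1 | 3,4,5-trimethoxyphenol | COc1cc(O)cc(OC)c1OC | starting material
2 | 4-bromo-3,5-dimethoxybenzaldehyde | COc1cc(C=O)cc(OC)c1Br | starting material
3 | 3,5-dimethoxy-4-(3,4,5-trimethoxyphenoxy)benzaldehyde (CD aldehyde) | COc1cc(C=O)cc(OC)c1Oc1cc(OC)c(OC)c(OC)c1 | intermediate
4 | 3,5-dimethoxy-4-(3,4,5-trimethoxyphenoxy)phenyl formate (CD aryl formate, not isolated) | O=COc1cc(OC)c(Oc2cc(OC)c(OC)c(OC)c2)c(OC)c1 | intermediate
5 | 3,5-dimethoxy-4-(3,4,5-trimethoxyphenoxy)phenol (CD phenol) | Oc1cc(OC)c(Oc2cc(OC)c(OC)c(OC)c2)c(OC)c1 | intermediate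
6 | 4-[3,5-dimethoxy-4-(3,4,5-trimethoxyphenoxy)phenoxy]-3,5-dimethoxybenzaldehyde (BCD aldehyde) | O=Cc1cc(OC)c(Oc2cc(OC)c(Oc3cc(OC)c(OC)c(OC)c3)c(OC)c2)c(OC)c1 | intermediate
7 | 4-[3,5-dimethoxy-4-(3,4,5-trimethoxyphenoxy)phenoxy]-3,5-dimethoxyphenyl formate (BCD aryl formate, not isolated) | O=COc1cc(OC)c(Oc2cc(OC)c(Oc3cc(OC)c(OC)c(OC)c3)c(OC)c2)c(OC)c1 | intermediate
8 | 4-[3,5-dimethoxy-4-(3,4,5-trimethoxyphenoxy)phenoxy]-3,5-dimethoxyphenol (BCD phenol) | Oc1cc(OC)c(Oc2cc(OC)c(Oc3cc(OC)c(OC)c(OC)c3)c(OC)c2)c(OC)c1 | intermediate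
9 | 4-methoxy-6-methyl-2H-pyran-2-one | COC1=CC(=O)OC(C)=C1 | starting material
10 | 6-(bromomethyl)-4-methoxy-2H-pyran-2-one | COC1=CC(=O)OC(CBr)=C1 | intermediate
11 | 6-({4-[3,5-dimethoxy-4-(3,4,5-trimethoxyphenoxy)phenoxy]-3,5-dimethoxyphenoxy}methyl)-4-methoxy-2H-pyran-2-one | COC1=CC(=O)OC(COc2cc(OC)c(Oc3cc(OC)c(Oc4cc(OC)c(OC)c(OC)c4)c(OC)c3)c(OC)c2)=C1 | intermediate
12 | methyl (2E)-6-(BCD-aryloxy)-3-methoxy-5-oxohex-2-enoate (ring-opened keto ester, present as its sodium enolate, not isolated) | COC(=O)/C=C(/OC)CC(=O)COc1cc(OC)c(Oc2cc(OC)c(Oc3cc(OC)c(OC)c(OC)c3)c(OC)c2)c(OC)c1 | intermediate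
13 | 2-(BCD-aryloxy)-5-methoxycyclohex-4-ene-1,3-dione (keto tautomer of 14, racemic at the transient CH(OAr) carbon, not isolated) | COC1=CC(=O)C(Oc2cc(OC)c(Oc3cc(OC)c(Oc4cc(OC)c(OC)c(OC)c4)c(OC)c3)c(OC)c2)C(=O)C1 | intermediate
14 | 2-{4-[3,5-dimethoxy-4-(3,4,5-trimethoxyphenoxy)phenoxy]-3,5-dimethoxyphenoxy}-5-methoxybenzene-1,3-diol | COc1cc(O)c(Oc2cc(OC)c(Oc3cc(OC)c(Oc4cc(OC)c(OC)c(OC)c4)c(OC)c3)c(OC)c2)c(O)c1 | intermediate
15 | 2-{4-[4-(3,4,5-trihydroxyphenoxy)-3,5-dihydroxyphenoxy]-3,5-dihydroxyphenoxy}benzene-1,3,5-triol (CNP0333502.0) | Oc1cc(O)c(Oc2cc(O)c(Oc3cc(O)c(Oc4cc(O)c(O)c(O)c4)c(O)c3)c(O)c2)c(O)c1 | target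

Total step count: 8. Longest linear sequence: 7 steps (steps 1, 2, 3, 4, 6, 7, 8); step 5 is a one-step side branch.

Steps most likely to fail

Step 7. The ring-opened material may stall as the unproductive C4 dienolate, be saponified and decarboxylated by adventitious water, or expel the BCD aryloxide at the temperature needed for closure. The fallback abandons the pyrone and attaches ring A by a third pass of the iterative chemistry; it sets out from BCD phenol 8 and returns to the route at target 15. Copper-catalysed coupling of 8 with 2 (CuI, picolinic acid, K3PO4, DMSO, 100 °C) would give the ABCD aldehyde 4-{4-[3,5-dimethoxy-4-(3,4,5-trimethoxyphenoxy)phenoxy]-3,5-dimethoxyphenoxy}-3,5-dimethoxybenzaldehyde F1. Baeyer–Villiger oxidation with mCPBA would give the ABCD aryl formate F2, which is methanolysed without isolation (K2CO3 cat., MeOH) to the nonamethyl ABCD phenol F3. BBr3 in CH2Cl2 would then cleave nine methyl ethers to give 15. Ring A of F3 is a 4-aryloxy-3,5-dimethoxyphenol, which maps onto the same 2-aryloxyphloroglucinol after demethylation.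

Step 3 (step 1 shares the risk). Oxidative addition to the doubly ortho-methoxylated bromide may be slow, so that hydrodebromination of 2 and oxidative decay of the electron-rich phenoxide outrun C–O bond formation. The fallback replaces copper catalysis by an uncatalysed addition–elimination; it sets out from CD phenol 5 and returns at BCD aldehyde 6. Phenol 5 would be heated with 4-fluoro-3,5-dimethoxybenzaldehyde (COc1cc(C=O)cc(OC)c1F, assumed to be a purchasable building block) and K2CO3 in DMSO at 120–140 °C. The para formyl group stabilises the Meisenheimer adduct and fluoride is small enough to sit between the two methoxy groups. This fallback makes no compound that is new to the route (F0). The same remedy would serve step 1, from phenol 1 to aldehyde 3.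

Step 8. The last of the eight ether cleavages may lag through boron chelation by neighbouring oxygens, and the decahydroxy product may be oxidised by air during aqueous work-up and chromatography. The fallback changes from isolating the free polyphenol to trapping it as a stable derivative; it sets out from 14 and returns at 15. After the same BBr3 treatment and quench, the crude material would be acetylated directly (Ac2O, pyridine, DMAP cat., rt) to the decaacetate of the target F4. On silica, F4 separates from incompletely demethylated acetates. Acid-catalysed transesterification (HCl 1.25 M in degassed MeOH, rt to 40 °C, argon) would then release 15 by evaporation alone, with no phenoxide exposed to oxygen.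

Further compounds
F1 | step 7 | 4-{4-[3,5-dimethoxy-4-(3,4,5-trimethoxyphenoxy)phenoxy]-3,5-dimethoxyphenoxy}-3,5-dimethoxybenzaldehyde (ABCD aldehyde) | O=Cc1cc(OC)c(Oc2cc(OC)c(Oc3cc(OC)c(Oc4cc(OC)c(OC)c(OC)c4)c(OC)c3)c(OC)c2)c(OC)c1
F2 | step 7 | 4-{4-[3,5-dimethoxy-4-(3,4,5-trimethoxyphenoxy)phenoxy]-3,5-dimethoxyphenoxy}-3,5-dimethoxyphenyl formate (ABCD aryl formate) | O=COc1cc(OC)c(Oc2cc(OC)c(Oc3cc(OC)c(Oc4cc(OC)c(OC)c(OC)c4)c(OC)c3)c(OC)c2)c(OC)c1
F3 | step 7 | 4-{4-[3,5-dimethoxy-4-(3,4,5-trimethoxyphenoxy)phenoxy]-3,5-dimethoxyphenoxy}-3,5-dimethoxyphenol (nonamethyl ABCD phenol) | Oc1cc(OC)c(Oc2cc(OC)c(Oc3cc(OC)c(Oc4cc(OC)c(OC)c(OC)c4)c(OC)c3)c(OC)c2)c(OC)c1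
F0 | step 3 | none | none
F4 | step 8 | decaacetate of the target | CC(=O)Oc1cc(OC(C)=O)c(Oc2cc(OC(C)=O)c(Oc3cc(OC(C)=O)c(Oc4cc(OC(C)=O)c(OC(C)=O)c(OC(C)=O)c4)c(OC(C)=O)c3)c(OC(C)=O)c2)c(OC(C)=O)c1
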